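The route rests on disconnecting the trisubstituted C10'=C11' alkene of the side chain (C1' is the ring CH2, C15' the isopropylidene carbon). The feature exploited is that the C11' methyl lies cis to C9' on this (E)-alkene: raised to the carboxyl level, that methyl carbon and O9' fit into a five-membered butenolide ring (O9', C9', C10', C11', C=O). Closing this ring by olefin metathesis makes C10'=C11' and fixes its geometry in one operation. The precursor is the O9' ester of 2-(4-methylpent-3-enyl)acrylic acid with a C10' vinyl carbinol carrying the syn-8',9'-diol, O8' and the phenol being silyl ethers. Lactone reduction, deoxygenation, desilylation and phenol oxidation follow.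

Key step: step 11

Remark: the sense of induction in step 4 is taken as the established one for this reagent class, the allylborane made from (−)-Ipc2BOMe (from (+)-α-pinene) adding to the Si face of an aldehyde.

Abbreviations: TBS = tert-butyldimethylsilyl; Ipc = isopinocampheyl; "aryl" in names = 2-(tert-butyldimethylsilyloxy)-3-methylphenyl.

Step 1
Reactants: 1 2-bromo-6-methylphenol
Product: 2 (2-bromo-6-methylphenoxy)(tert-butyl)dimethylsilane
Conditions: TBSCl, imidazole, DMF, rt → 40 °C
Reagents that add atoms: tert-butyldimethylsilyl chloride, CC(C)(C)[Si](C)(C)Cl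
Why: Imidazole-promoted O-silylation masks the acidic phenol before the organomagnesium step, and the resulting 2,6-disubstituted aryl silyl ether is hindered enough to last until the fluoride treatment in step 14.

Step 2
Reactants: 2 (2-bromo-6-methylphenoxy)(tert-butyl)dimethylsilane; 3 geranyl bromide, (2E)-1-bromo-3,7-dimethylocta-2,6-diene
Product: 5 tert-butyl{2-[(2E)-3,7-dimethylocta-2,6-dien-1-yl]-6-methylphenoxy}dimethylsilane, via arylmagnesium bromide 4 (not isolated)
Conditions: Mg, THF, 40 °C; then 3, CuI (5 mol%), THF, −20 → 0 °C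
Reagents that add atoms: none
Why: Magnesium insertion into the aryl C–Br bond followed by copper-catalysed coupling of the Grignard reagent with the allylic bromide (Kumada-type allylic substitution) should join the aryl carbon to the primary carbon of 3 with the (E)-alkene intact, the arylmagnesium species being far less prone than an aryllithium to the O→C silyl shift (retro-Brook).

Step 3
Reactants: 5 tert-butyl{2-[(2E)-3,7-dimethylocta-2,6-dien-1-yl]-6-methylphenoxy}dimethylsilane
Product: 7 (2E,6E)-8-aryl-2,6-dimethylocta-2,6-dienal, via allylic alcohol 6 (not isolated)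
Conditions: SeO2 (0.3 equiv), t-BuOOH, salicylic acid (0.1 equiv), CH2Cl2, rt; crude, then MnO2, CH2Cl2, rt
Reagents that add atoms: selenium dioxide, O=[Se]=O (oxygen carrier); tert-butyl hydroperoxide, CC(C)(C)OO (terminal oxygen source)
Why: Riley allylic oxidation in its catalytic form proceeds by an ene reaction and [2,3]-sigmatropic shift at the (E)-methyl of the terminal isopropylidene unit, the more accessible of the two trisubstituted alkenes, and MnO2 should then converge the allylic alcohol and any aldehyde already formed on the (E)-enal.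

Step 4
Reactants: 7 (2E,6E)-8-aryl-2,6-dimethylocta-2,6-dienal; 8 allyl methoxymethyl ether
Product: 11 (3R,4R,5E,9E)-11-aryl-3-(methoxymethoxy)-5,9-dimethylundeca-1,5,9-trien-4-ol, via (Z)-alkoxyallylborane 9 (not isolated), via O8' borinate 10 (not isolated)
Conditions: 8, s-BuLi, THF, −78 °C; (−)-Ipc2BOMe; BF3·OEt2; then 7, −78 °C; NaBO3·4H2O, THF/H2O, rt
Reagents that add atoms: none
Why: In this Brown γ-alkoxyallylboration the chelated (Z)-alkoxyallyl anion is transferred to boron and borane 9 adds to the aldehyde through a chair six-membered transition state, so the (Z)-geometry fixes the syn relation of C8' and C9' while the isopinocampheyl groups from (+)-α-pinene direct attack to the Si face of the aldehyde, which should give the (8'R,9'R) isomer (C4 and C3 of 11).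

Step 5
Reactants: 11 (3R,4R,5E,9E)-11-aryl-3-(methoxymethoxy)-5,9-dimethylundeca-1,5,9-trien-4-ol
Product: 12 O8' tert-butyldimethylsilyl ether of 11
Conditions: TBSOTf, 2,6-lutidine, CH2Cl2, −78 °C
Reagents that add atoms: tert-butyldimethylsilyl trifluoromethanesulfonate, CC(C)(C)[Si](C)(C)OS(=O)(=O)C(F)(F)F
Why: Silylation of the hindered secondary allylic hydroxyl with the silyl triflate and a hindered pyridine base is fast at low temperature and should leave the acetal at O9' untouched.

Step 6
Reactants: 12 O8' tert-butyldimethylsilyl ether of 11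
Product: 14 (3R,4R,5E,9E)-4-(tert-butyldimethylsilyloxy)-11-aryl-5,9-dimethylundeca-1,5,9-trien-3-ol, via O9' bromomethyl ether 13 (not isolated)
Conditions: Me2BBr, CH2Cl2, −78 °C; then THF/aq. NaHCO3
Reagents that add atoms: none
Why: Me2BBr cleaves methoxymethyl ethers at −78 °C by binding the methoxy oxygen and passing bromide to the acetal carbon, and the bromomethyl ether 13 so formed is hydrolysed on bicarbonate work-up, a known acetal cleavage under which silyl ethers and alkenes should be inert and no cation develops at the allylic C9'.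

Step 7
Reactants: 15 diethyl malonate; 16 5-bromo-2-methylpent-2-ene
Product: 17 diethyl 2-(4-methylpent-3-en-1-yl)propanedioate
Conditions: NaH, THF/DMF, 0 °C; then 16, 60 °C
Reagents that add atoms: none
Why: In this malonic ester alkylation the sodium enolate displaces the primary bromide by SN2, an excess of 15 suppressing dialkylation.

Step 8
Reactants: 17 diethyl 2-(4-methylpent-3-en-1-yl)propanedioate
Product: 18 2-(4-methylpent-3-en-1-yl)propanedioic acid
Conditions: KOH, EtOH/H2O, reflux; then 1 M HCl, 0 °C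
Reagents that add atoms: potassium hydroxide, [K+].[OH-] (hydroxide oxygen ends in each carboxyl group)
Why: Saponification of both esters followed by cold, dilute acidification should give the malonic acid without touching the trisubstituted alkene.

Step 9
Reactants: 18 2-(4-methylpent-3-en-1-yl)propanedioic acid
Product: 19 6-methyl-2-methylidenehept-5-enoic acid, the 2-(4-methylpent-3-enyl)acrylic acid
Conditions: (CH2O)n, Et2NH, EtOAc, reflux
Reagents that add atoms: paraformaldehyde, as formaldehyde C=O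
Why: Mannich condensation of the monosubstituted malonic acid with formaldehyde and the secondary amine, followed by decarboxylative elimination of the amine, is the standard way to a 2-substituted acrylic acid.

Step 10
Reactants: 14 (3R,4R,5E,9E)-4-(tert-butyldimethylsilyloxy)-11-aryl-5,9-dimethylundeca-1,5,9-trien-3-ol; 19 6-methyl-2-methylidenehept-5-enoic acid
Product: 20 (3R,4R,5E,9E)-4-(tert-butyldimethylsilyloxy)-11-aryl-5,9-dimethylundeca-1,5,9-trien-3-yl 6-methyl-2-methylidenehept-5-enoate
Conditions: DCC, DMAP, CH2Cl2, 0 °C → rt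
Reagents that add atoms: none
Why: Steglich esterification transfers the carbodiimide-activated acid through DMAP to the secondary allylic O9'–H under neutral conditions that should neither move the neighbouring silyl group nor affect C9'.

Step 11
Reactants: 20 (3R,4R,5E,9E)-4-(tert-butyldimethylsilyloxy)-11-aryl-5,9-dimethylundeca-1,5,9-trien-3-yl 6-methyl-2-methylidenehept-5-enoate
Product: 21 (5R)-5-[(1R,2E,6E)-1-(tert-butyldimethylsilyloxy)-8-aryl-2,6-dimethylocta-2,6-dien-1-yl]-3-(4-methylpent-3-en-1-yl)furan-2(5H)-one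
Conditions: RuCl2(=CHPh)(PCy3)(H2IMes) (10 mol%), toluene (0.005 M), 80 °C, Ar sparge
Reagents that add atoms: none
Why: The benzylidene of the catalyst is exchanged for the unhindered C10' vinyl group, the new ruthenium alkylidene adds across the 1,1-disubstituted acrylate alkene held nearby by the O9' ester, and cycloreversion of the metallacyclobutane expels ethylene and leaves the C10'=C11' bond. The closest known reaction type is ring-closing metathesis of 2-substituted acrylates of secondary allylic alcohols to α-substituted butenolides with this second-generation Grubbs catalyst. The one ring closed, the five-membered unsaturated lactone O9'–C9'–C10'=C11'–C(=O), forms by intramolecular alkene metathesis joining C10' to C11' (carbene [2+2] and retro-[2+2], not a polar closure). No stereocentre is made and C8' and C9' are not touched; the ring forces C9' and the carbonyl carbon to be cis on the new alkene, which becomes the (E)-geometry once that carbon is reduced to CH3. The step needs chemoselectivity for the two terminal alkenes over the three trisubstituted ones, which their much slower reaction with the catalyst should secure, and through them only cyclobutenes or a medium ring could form. High dilution and loss of ethylene should favour cyclisation over cross-metathesis dimerisation.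

Step 12
Reactants: 21 (5R)-5-[(1R,2E,6E)-1-(tert-butyldimethylsilyloxy)-8-aryl-2,6-dimethylocta-2,6-dien-1-yl]-3-(4-methylpent-3-en-1-yl)furan-2(5H)-one
Product: 22 (2Z,4R,5R,6E,10E)-5-(tert-butyldimethylsilyloxy)-12-aryl-6,10-dimethyl-2-(4-methylpent-3-en-1-yl)dodeca-2,6,10-triene-1,4-diol
Conditions: i-Bu2AlH (4 equiv), CH2Cl2, −78 → 0 °C; aq. KNaC4H4O6
Reagents that add atoms: none
Why: Two hydride transfers take the lactone through the lactol aluminate and the ring-opened enal to the allylic alcohol (the known reduction of butenolides to (Z)-2-ene-1,4-diols), so the cis relation of C9' and the former carbonyl carbon should be kept.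

Step 13
Reactants: 22 (2Z,4R,5R,6E,10E)-5-(tert-butyldimethylsilyloxy)-12-aryl-6,10-dimethyl-2-(4-methylpent-3-en-1-yl)dodeca-2,6,10-triene-1,4-diol
Product: 24 (6E,8R,9R,10E,14E)-9-(tert-butyldimethylsilyloxy)-16-aryl-2,6,10,14-tetramethylhexadeca-2,6,10,14-tetraen-8-ol, via pyridinium sulfate 23 (not isolated)
Conditions: SO3·pyridine (1.1 equiv), THF, 0 °C; then LiAlH4, THF, 0 °C → rt
Reagents that add atoms: none
Why: In this Corey-type deoxygenation of an allylic alcohol through its sulfate monoester, the unhindered primary hydroxyl should be sulfated in preference to the secondary O9'–H next to the silyloxy-bearing C8', and hydride then displaces sulfate at the primary carbon without allylic transposition, leaving the (E)-C10'=C11' alkene with its methyl group.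

Step 14
Reactants: 24 (6E,8R,9R,10E,14E)-9-(tert-butyldimethylsilyloxy)-16-aryl-2,6,10,14-tetramethylhexadeca-2,6,10,14-tetraen-8-ol
Product: 25 2-[(2E,6E,8R,9R,10E)-8,9-dihydroxy-3,7,11,15-tetramethylhexadeca-2,6,10,14-tetraen-1-yl]-6-methylphenol
Conditions: Bu4NF, THF, 0 °C → rt
Reagents that add atoms: none
Why: Fluoride cleaves both Si–O bonds (driven by Si–F bond formation) without the acid that the bis-allylic diol would not tolerate, and any silyl migration between O8' and O9' or partial desilylation in the preceding hydride steps is erased here.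

Step 15
Reactants: 25 2-[(2E,6E,8R,9R,10E)-8,9-dihydroxy-3,7,11,15-tetramethylhexadeca-2,6,10,14-tetraen-1-yl]-6-methylphenol
Product: 26 2-[(2E,6E,8R,9R,10E)-8,9-dihydroxy-3,7,11,15-tetramethylhexadeca-2,6,10,14-tetraen-1-yl]-6-methylcyclohexa-2,5-diene-1,4-dione
Conditions: (KSO3)2NO, KH2PO4, H2O/acetone, rt
Reagents that add atoms: potassium nitrosodisulfonate, [K+].[K+].[O-]S(=O)(=O)N([O])S(=O)(=O)[O-]
Why: In the Teuber oxidation one nitrosodisulfonate radical abstracts the phenolic hydrogen and a second adds at the free para position, so a 2,6-disubstituted phenol should give the 1,4-benzoquinone while alkenes and the diol are left alone.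

Compound list
1 | 2-bromo-6-methylphenol | Cc1cccc(Br)c1O | starting material
2 | (2-bromo-6-methylphenoxy)(tert-butyl)dimethylsilane | Cc1cccc(Br)c1O[Si](C)(C)C(C)(C)C | intermediate
3 | geranyl bromide, (2E)-1-bromo-3,7-dimethylocta-2,6-diene | CC(C)=CCC/C(C)=C/CBr | starting material
4 | [2-(tert-butyldimethylsilyloxy)-3-methylphenyl]magnesium bromide | Cc1cccc([Mg]Br)c1O[Si](C)(C)C(C)(C)C | intermediate
5 | tert-butyl{2-[(2E)-3,7-dimethylocta-2,6-dien-1-yl]-6-methylphenoxy}dimethylsilane | CC(C)=CCC/C(C)=C/Cc1cccc(C)c1O[Si](C)(C)C(C)(C)C | intermediate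
6 | (2E,6E)-8-[2-(tert-butyldimethylsilyloxy)-3-methylphenyl]-2,6-dimethylocta-2,6-dien-1-ol | OC/C(C)=C/CC/C(C)=C/Cc1cccc(C)c1O[Si](C)(C)C(C)(C)C | intermediate
7 | (2E,6E)-8-[2-(tert-butyldimethylsilyloxy)-3-methylphenyl]-2,6-dimethylocta-2,6-dienal | O=C/C(C)=C/CC/C(C)=C/Cc1cccc(C)c1O[Si](C)(C)C(C)(C)C | intermediate
8 | allyl methoxymethyl ether, 3-(methoxymethoxy)prop-1-ene | C=CCOCOC | starting material
9 | [(2Z)-3-(methoxymethoxy)prop-2-en-1-yl]bis[(1R,2S,3R,5R)-2,6,6-trimethylbicyclo[3.1.1]heptan-3-yl]borane (isopinocampheyl groups from (+)-α-pinene) | COCO/C=C\CB([C@@H]1C[C@@H]2C[C@H]([C@H]1C)C2(C)C)[C@@H]1C[C@@H]2C[C@H]([C@H]1C)C2(C)C | intermediate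
10 | O8' diisopinocampheylborinate of 11 | C=C[C@@H](OCOC)[C@H](OB([C@@H]1C[C@@H]2C[C@H]([C@H]1C)C2(C)C)[C@@H]1C[C@@H]2C[C@H]([C@H]1C)C2(C)C)/C(C)=C/CC/C(C)=C/Cc1cccc(C)c1O[Si](C)(C)C(C)(C)C | intermediate
11 | (3R,4R,5E,9E)-11-[2-(tert-butyldimethylsilyloxy)-3-methylphenyl]-3-(methoxymethoxy)-5,9-dimethylundeca-1,5,9-trien-4-ol; (8'R,9'R), O8'–H free, O9' methoxymethyl ether | C=C[C@@H](OCOC)[C@H](O)/C(C)=C/CC/C(C)=C/Cc1cccc(C)c1O[Si](C)(C)C(C)(C)C | intermediate
12 | tert-butyl{[(3R,4R,5E,9E)-11-[2-(tert-butyldimethylsilyloxy)-3-methylphenyl]-3-(methoxymethoxy)-5,9-dimethylundeca-1,5,9-trien-4-yl]oxy}dimethylsilane | C=C[C@@H](OCOC)[C@H](O[Si](C)(C)C(C)(C)C)/C(C)=C/CC/C(C)=C/Cc1cccc(C)c1O[Si](C)(C)C(C)(C)C | intermediate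
13 | O9' bromomethyl ether, {[(3R,4R,5E,9E)-3-(bromomethoxy)-11-[2-(tert-butyldimethylsilyloxy)-3-methylphenyl]-5,9-dimethylundeca-1,5,9-trien-4-yl]oxy}(tert-butyl)dimethylsilane | C=C[C@@H](OCBr)[C@H](O[Si](C)(C)C(C)(C)C)/C(C)=C/CC/C(C)=C/Cc1cccc(C)c1O[Si](C)(C)C(C)(C)C | intermediate
14 | (3R,4R,5E,9E)-4-(tert-butyldimethylsilyloxy)-11-[2-(tert-butyldimethylsilyloxy)-3-methylphenyl]-5,9-dimethylundeca-1,5,9-trien-3-ol | C=C[C@@H](O)[C@H](O[Si](C)(C)C(C)(C)C)/C(C)=C/CC/C(C)=C/Cc1cccc(C)c1O[Si](C)(C)C(C)(C)C | intermediate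
15 | diethyl malonate | CCOC(=O)CC(=O)OCC | starting material
16 | 5-bromo-2-methylpent-2-ene | CC(C)=CCCBr | starting material
17 | diethyl 2-(4-methylpent-3-en-1-yl)propanedioate | CCOC(=O)C(CCC=C(C)C)C(=O)OCC | intermediate
18 | 2-(4-methylpent-3-en-1-yl)propanedioic acid | OC(=O)C(CCC=C(C)C)C(=O)O | intermediate
19 | 6-methyl-2-methylidenehept-5-enoic acid | C=C(CCC=C(C)C)C(=O)O | intermediate
20 | (3R,4R,5E,9E)-4-(tert-butyldimethylsilyloxy)-11-[2-(tert-butyldimethylsilyloxy)-3-methylphenyl]-5,9-dimethylundeca-1,5,9-trien-3-yl 6-methyl-2-methylidenehept-5-enoate | C=C[C@@H](OC(=O)C(=C)CCC=C(C)C)[C@H](O[Si](C)(C)C(C)(C)C)/C(C)=C/CC/C(C)=C/Cc1cccc(C)c1O[Si](C)(C)C(C)(C)C | intermediate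
21 | (5R)-5-{(1R,2E,6E)-1-(tert-butyldimethylsilyloxy)-8-[2-(tert-butyldimethylsilyloxy)-3-methylphenyl]-2,6-dimethylocta-2,6-dien-1-yl}-3-(4-methylpent-3-en-1-yl)furan-2(5H)-one | CC(C)=CCCC1=C[C@@H](OC1=O)[C@H](O[Si](C)(C)C(C)(C)C)/C(C)=C/CC/C(C)=C/Cc1cccc(C)c1O[Si](C)(C)C(C)(C)C | intermediate
22 | (2Z,4R,5R,6E,10E)-5-(tert-butyldimethylsilyloxy)-12-[2-(tert-butyldimethylsilyloxy)-3-methylphenyl]-6,10-dimethyl-2-(4-methylpent-3-en-1-yl)dodeca-2,6,10-triene-1,4-diol | CC(C)=CCC/C(CO)=C/[C@@H](O)[C@H](O[Si](C)(C)C(C)(C)C)/C(C)=C/CC/C(C)=C/Cc1cccc(C)c1O[Si](C)(C)C(C)(C)C | intermediate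
23 | pyridinium salt of the C1 sulfate monoester of 22 | CC(C)=CCC/C(COS(=O)(=O)[O-])=C/[C@@H](O)[C@H](O[Si](C)(C)C(C)(C)C)/C(C)=C/CC/C(C)=C/Cc1cccc(C)c1O[Si](C)(C)C(C)(C)C.c1cc[nH+]cc1 | intermediate
24 | (6E,8R,9R,10E,14E)-9-(tert-butyldimethylsilyloxy)-16-[2-(tert-butyldimethylsilyloxy)-3-methylphenyl]-2,6,10,14-tetramethylhexadeca-2,6,10,14-tetraen-8-ol | CC(C)=CCC/C(C)=C/[C@@H](O)[C@H](O[Si](C)(C)C(C)(C)C)/C(C)=C/CC/C(C)=C/Cc1cccc(C)c1O[Si](C)(C)C(C)(C)C | intermediate
25 | 2-[(2E,6E,8R,9R,10E)-8,9-dihydroxy-3,7,11,15-tetramethylhexadeca-2,6,10,14-tetraen-1-yl]-6-methylphenol | CC(C)=CCC/C(C)=C/[C@@H](O)[C@H](O)/C(C)=C/CC/C(C)=C/Cc1cccc(C)c1O | intermediate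
26 | 2-[(2E,6E,8R,9R,10E)-8,9-dihydroxy-3,7,11,15-tetramethylhexadeca-2,6,10,14-tetraen-1-yl]-6-methylcyclohexa-2,5-diene-1,4-dione | CC(C)=CCC/C(C)=C/[C@@H](O)[C@H](O)/C(C)=C/CC/C(C)=C/CC1=CC(=O)C=C(C)C1=O | target

Total step count: 15.
Longest linear sequence: 12 steps (steps 1 to 6 and 10 to 15, from 1 to 26); the acid branch is steps 7 to 9.

Steps most likely to fail

Step 11 (key step). The vinyl-bound ruthenium carbene may close only slowly onto the hindered, electron-poor 1,1-disubstituted acrylate, so that it is consumed by intermolecular cross-metathesis or the catalyst decays before cyclisation. The fallback moves the tether to O8', so that a six-membered unsaturated lactone, which closes more readily, carries the same cis relation between C9' and the carbonyl carbon. It sets out from 11, whose O8'–H is free. Esterification with 19 (DCC, DMAP) should give the O8' acrylate ester F1, and ring-closing metathesis with the same catalyst the 5,6-dihydropyran-2-one F2. i-Bu2AlH should open this to the (Z)-enediol F3. SO3·pyridine should give the primary pyridinium sulfate F4, which LiAlH4 reduces to the C11'-methyl methoxymethyl ether F5. ZnBr2 with n-PrSH (the thiol traps the acetal carbon, so no cyclic formal forms with the neighbouring hydroxyl) should then give the aryl silyl ether diol F6, and Bu4NF returns the route to 25.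

Step 13. Sulfation may also occur at the secondary O9'–H, or the O9' alkoxide may displace the primary sulfate in place of hydride and close a 2,5-dihydrofuran. The fallback blocks O9' before the primary position is activated. It sets out from 22. TBSOTf and 2,6-lutidine should give the tetrakis-silyl ether F7. Camphorsulfonic acid in MeOH/CH2Cl2 at 0 °C should free only the primary allylic position, giving the primary alcohol F8. PPh3 and CBr4 should give the allylic bromide F9, and LiEt3BH should displace bromide at the primary carbon to give the tris-silyl ether F10. Bu4NF then cleaves all three silyl ethers and returns the route to 25.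

Step 6. Under the Lewis acid the neighbouring O8' silyl group may be lost or may shift, or the O8' oxygen may capture the activated acetal carbon to give a cyclic formal. The fallback removes the acetal before any silyl group sits on the diol and differentiates the two hydroxyls by sterics. It sets out from 11. ZnBr2 with n-PrSH should give the syn-diol F11. Slow esterification with one equivalent of 19 (DCC, DMAP, −20 °C) should acylate the less hindered hydroxyl, O9' next to the vinyl group, in preference to O8' next to the methyl-bearing alkene, giving the O9' hydroxy ester F12. TBSOTf and 2,6-lutidine then silylate O8' and return the route to 20.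

Further compounds
F1 | step 11 | (3R,4R,5E,9E)-11-[2-(tert-butyldimethylsilyloxy)-3-methylphenyl]-3-(methoxymethoxy)-5,9-dimethylundeca-1,5,9-trien-4-yl 6-methyl-2-methylidenehept-5-enoate | C=C[C@@H](OCOC)[C@H](OC(=O)C(=C)CCC=C(C)C)/C(C)=C/CC/C(C)=C/Cc1cccc(C)c1O[Si](C)(C)C(C)(C)C
F2 | step 11 | (5R,6R)-6-{(2E,6E)-8-[2-(tert-butyldimethylsilyloxy)-3-methylphenyl]-6-methylocta-2,6-dien-2-yl}-5-(methoxymethoxy)-3-(4-methylpent-3-en-1-yl)-5,6-dihydro-2H-pyran-2-one | CC(C)=CCCC1=C[C@@H](OCOC)[C@H](OC1=O)/C(C)=C/CC/C(C)=C/Cc1cccc(C)c1O[Si](C)(C)C(C)(C)C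
F3 | step 11 | (2Z,4R,5R,6E,10E)-12-[2-(tert-butyldimethylsilyloxy)-3-methylphenyl]-4-(methoxymethoxy)-6,10-dimethyl-2-(4-methylpent-3-en-1-yl)dodeca-2,6,10-triene-1,5-diol | CC(C)=CCC/C(CO)=C/[C@@H](OCOC)[C@H](O)/C(C)=C/CC/C(C)=C/Cc1cccc(C)c1O[Si](C)(C)C(C)(C)C
F4 | step 11 | pyridinium salt of the C1 sulfate monoester of F3 | CC(C)=CCC/C(COS(=O)(=O)[O-])=C/[C@@H](OCOC)[C@H](O)/C(C)=C/CC/C(C)=C/Cc1cccc(C)c1O[Si](C)(C)C(C)(C)C.c1cc[nH+]cc1
F5 | step 11 | (6E,8R,9R,10E,14E)-16-[2-(tert-butyldimethylsilyloxy)-3-methylphenyl]-8-(methoxymethoxy)-2,6,10,14-tetramethylhexadeca-2,6,10,14-tetraen-9-ol | CC(C)=CCC/C(C)=C/[C@@H](OCOC)[C@H](O)/C(C)=C/CC/C(C)=C/Cc1cccc(C)c1O[Si](C)(C)C(C)(C)C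
F6 | step 11 | (6E,8R,9R,10E,14E)-16-[2-(tert-butyldimethylsilyloxy)-3-methylphenyl]-2,6,10,14-tetramethylhexadeca-2,6,10,14-tetraene-8,9-diol | CC(C)=CCC/C(C)=C/[C@@H](O)[C@H](O)/C(C)=C/CC/C(C)=C/Cc1cccc(C)c1O[Si](C)(C)C(C)(C)C
F7 | step 13 | 1-O,4-O-bis(tert-butyldimethylsilyl) ether of 22 (all four oxygens silylated) | CC(C)=CCC/C(CO[Si](C)(C)C(C)(C)C)=C/[C@@H](O[Si](C)(C)C(C)(C)C)[C@H](O[Si](C)(C)C(C)(C)C)/C(C)=C/CC/C(C)=C/Cc1cccc(C)c1O[Si](C)(C)C(C)(C)C
F8 | step 13 | (2Z,4R,5R,6E,10E)-4,5-bis(tert-butyldimethylsilyloxy)-12-[2-(tert-butyldimethylsilyloxy)-3-methylphenyl]-6,10-dimethyl-2-(4-methylpent-3-en-1-yl)dodeca-2,6,10-trien-1-ol | CC(C)=CCC/C(CO)=C/[C@@H](O[Si](C)(C)C(C)(C)C)[C@H](O[Si](C)(C)C(C)(C)C)/C(C)=C/CC/C(C)=C/Cc1cccc(C)c1O[Si](C)(C)C(C)(C)C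
F9 | step 13 | primary allylic bromide from F8 (CH2Br in place of CH2OH) | CC(C)=CCC/C(CBr)=C/[C@@H](O[Si](C)(C)C(C)(C)C)[C@H](O[Si](C)(C)C(C)(C)C)/C(C)=C/CC/C(C)=C/Cc1cccc(C)c1O[Si](C)(C)C(C)(C)C
F10 | step 13 | O9' tert-butyldimethylsilyl ether of 24, (6E,8R,9R,10E,14E)-8,9-bis(tert-butyldimethylsilyloxy)-16-[2-(tert-butyldimethylsilyloxy)-3-methylphenyl]-2,6,10,14-tetramethylhexadeca-2,6,10,14-tetraene | CC(C)=CCC/C(C)=C/[C@@H](O[Si](C)(C)C(C)(C)C)[C@H](O[Si](C)(C)C(C)(C)C)/C(C)=C/CC/C(C)=C/Cc1cccc(C)c1O[Si](C)(C)C(C)(C)C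
F11 | step 6 | (3R,4R,5E,9E)-11-[2-(tert-butyldimethylsilyloxy)-3-methylphenyl]-5,9-dimethylundeca-1,5,9-triene-3,4-diol | C=C[C@@H](O)[C@H](O)/C(C)=C/CC/C(C)=C/Cc1cccc(C)c1O[Si](C)(C)C(C)(C)C
F12 | step 6 | (3R,4R,5E,9E)-11-[2-(tert-butyldimethylsilyloxy)-3-methylphenyl]-4-hydroxy-5,9-dimethylundeca-1,5,9-trien-3-yl 6-methyl-2-methylidenehept-5-enoate | C=C[C@@H](OC(=O)C(=C)CCC=C(C)C)[C@H](O)/C(C)=C/CC/C(C)=C/Cc1cccc(C)c1O[Si](C)(C)C(C)(C)C
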